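The numbers are those of an exercise; the flask was simulated.

common to all: starting material 0.086 M; coupling partner 1.05 equiv; protic impurity 8.60 mM; free catalyst 0.1 mol%; time 4.0 d
- Tuesday's: temperature 50 °C
- Wednesday's: temperature 65 °C
- Saturday's: temperature 20 °C
- Friday's: temperature 35 °C

- which flask leads in amount of intermediate, in percent of the starting material charged ("all alike" within 1.5 percentage points) (Tuesday's / Wednesday's / Saturday's / Friday's / all alike)
- how much intermediate is there at the end, in percent of the starting material charged: Tuesday's
- how much intermediate is there at the end, in percent of the starting material charged: Wednesday's
- how much intermediate is there at the end, in percent of the starting material charged: Saturday's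
- how much intermediate is there at the end, in percent of the starting material charged: Friday's

- all constants are for 35 °C and move with temperature by the activation energies

    starting material + protic impurity → quenched substrate (k1 = 0.0095 M⁻¹ min⁻¹, Ea1 = 67.0 kJ mol⁻¹)
    starting material + free catalyst → free catalyst + intermediate (k2 = 3.4 M⁻¹ min⁻¹, Ea2 = 41.0 kJ mol⁻¹)
    free catalyst → spent catalyst (k3 = 0.0044 min⁻¹, Ea3 = 90.0 kJ mol⁻¹)
    coupling partner + free catalyst + intermediate → free catalyst + target (k4 = 51 M⁻² min⁻¹, Ea4 = 48.0 kJ mol⁻¹)
    (constants at 35 °C)

1. Time came first. Each flask ran 4.0 d, so I ranked the clocks of Wednesday's and Saturday's inside that span, shortest first. The life of the free catalyst is one over the constant of its death: 10.1 min in Wednesday's and 0.952 d in Saturday's. Saturday's life is shorter than the run, which lasts 4.20 such lives.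

2. The next clock was the protic impurity. Its loss is pseudo-first-order while [starting material] stays near its charge, with a life of 120 min in Wednesday's and 3.24 d in Saturday's. Saturday's quench is slower than Saturday's catalyst death, and Wednesday's likewise. Since the catalyst's life is the shorter clock in both flasks, I reckoned without the impurity, although its charge equals 10.0% of the starting material.

3. Since Saturday's catalyst life is shorter than the run, I took its death as finished and counted what one charge can do first. [free catalyst] at the start, times its life, times the constant of the step making intermediate, gave 17.7% for Saturday's. This is the catalyst's reach: the share of the starting material that one charge would turn over before it dies if [starting material] held at its charge.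

4. From coldest to hottest, catalyst death speeds up 140-fold, faster than the making step's 9.38-fold. So the reach fell with warmth: 6.65% in Friday's, 2.74% in Tuesday's and 1.22% in Wednesday's.

5. The starting material shrinks as it is used, so the share turned over is one minus the exponential of minus the reach. Part of Saturday's intermediate also goes on to target, about 1.84% by the ratio of the two steps. I committed to 14.4% for Saturday's after that trim, then, with no trim taken, 6.43% for Friday's, 2.70% for Tuesday's and 1.21% for Wednesday's, with Saturday's ahead.

The forecast also named Saturday's, with 13.9% there (12.8% to 15%), 6% in Friday's, 2.6% in Tuesday's and 1.2% in Wednesday's. Its ground was every flask stalling at catalyst death, “with the coldest getting by far the most catalytic work done”. My Saturday's figure stood above its number, and so did my Friday's.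

The simulation gave Saturday's the lead at 14.1%, with 6.05% in Friday's, 2.61% in Tuesday's and 1.19% in Wednesday's. Saturday's still held 1.50% of its catalyst free at 4.00 d, and at 40.0 d its intermediate read 14.3%. Saturday's intermediate and target together came to 15.6%, against 16.2% from its reach. Wednesday's reach of 1.22% stood beside the neighbour flask, Wednesday's read at 2.5 d, which held 1.19% intermediate.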